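Hold one balance throughout: what was charged as substrate stands as substrate, intermediate, target or isomer of the product, and each by-product counts one turn of the splitting of intermediate.

    2 reagent → self-condensation product (k1 = 1.66 × 10⁻⁴ /M/s, Ea1 = 81.0 kJ/mol)
    target ⇌ isomer of the product (K2 = 0.33, k2 = 3.20 × 10⁻⁵ /s, Ea2 = 105 kJ/mol, ΔH2 = 15.0 kJ/mol)
    substrate + reagent ⇌ intermediate (K3 = 639 /M, k3 = 0.00443 /M/s, Ea3 = 76.0 kJ/mol, ΔH3 = −60.0 kJ/mol)
    intermediate ⇌ target + by-product (K4 = 0.79 M, k4 = 1.20 × 10⁻⁵ /s, Ea4 = 113 kJ/mol, ΔH4 = 7.00 kJ/mol)
    gas ⇌ reagent, rate k5*(csat - [reagent]) (k5 = 0.00747 /s, csat = 45 mM)
    (constants at 40 °C)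

all flasks: substrate 0.51 M; gas 45 mM (held); time 8.0 d
- grey: temperature 60 °C
- ochre: temperature 40 °C
- blue: temperature 80 °C

- two of one species on the left: rate k times its square, two consumed each time
- at the start none of reagent is dissolved
- all constants are for 40 °C and move with temperature by the activation energies and enthalpies

* the best flask by amount of target, in percent of the substrate charged; "all alike" if 1.5 percentage points covers them all (grey / ochre / blue / all alike)
* amount of target at the end, in percent of the substrate charged, grey
* amount of target at the end, in percent of the substrate charged, ochre
* amount of target at the end, in percent of the substrate charged, blue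

Count turnovers first. Splitting has a smaller constant than isomerisation or binding at saturated reagent, yet it still gets 8.29 turnovers in ochre, and blue speeds it up by a factor of 140. So compare the ochre and blue flasks at equilibrium, which is thermodynamic control. Set [reagent] to saturation, because even in blue self-condensation drains it at 5.07 × 10⁻⁴ /s, slower than the gas feeds it at 0.00747 /s.

Let x be [by-product], which equals [target] plus [isomer of the product]. Then [target] is x divided by one plus the isomer constant. [Intermediate] is [target] times x over the splitting constant, and [substrate] is [intermediate] over the binding constant times [reagent]. The balance collapses to charge = x + x·x/C. Here C, the room of a flask, is the splitting constant times one plus the isomer constant, divided by one plus the inverse of binding constant times [reagent]. In ochre it is 1.02 M.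

For blue, raise each rate factor to the power enthalpy over activation energy. The isomer constant becomes 0.634, binding 47.0 /M, splitting 1.07 M. Solve the quadratic:

| flask | room C | by-product x | target, share of charge |
|---|---|---|---|
| ochre | 1.02 M | 0.373 M | 55.0 % |
| blue | 1.19 M | 0.385 M | 46.2 % |

The two counts lie close. They part at the division: the isomer takes 38.8 % of x in blue, more than the 24.8 % in ochre, so blue ends lower. Leave grey unreckoned.

The forecast says 51.5 % for grey, 55 % for ochre and 46 % for blue, and picks ochre: “so all flasks reach equilibrium”. My blue, with reagent at saturation, stands 0.20 percentage points above its figure.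

The simulation gives 51.5 % in grey, 55.0 % in ochre and 46.0 % in blue, and the best flask is ochre.

Ochre holds by-product 0.373 M at 8.00 d, where the room counted 0.373 M, and at 80.0 d its target still reads 55.0 %. Now charge a neighbour of ochre with 2.0 M of substrate, all else held. Temperature and gas are unchanged, so C stays 1.02 M. The same root counts x = 1.01 M, and target comes to 37.8 % of that charge. The neighbour ends with by-product 1.01 M, intermediate 48.1 % and target 37.8 %.

(The rate constants were chosen freely; no experiment stands behind them.)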